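**Plan**

Numbering: oxolane O1, C2 (bears ring A, 4-hydroxy-3,5-dimethoxyphenyl), C3 (bears C9H2OH), C4 (bears the C7' ketone with ring B), C5. The retrosynthesis cuts O1–C2 first, then C4–C7', then C2–C3, leaving a succinate (C9–C3–C4–C5) and two molecules of O-benzylsyringaldehyde.
Enabling feature: C2 is bonded to O1 and to the para-hydroxyaryl ring A, so it is the methide carbon of a ring A p-quinone methide to which the C5 hydroxyl has added. Ring B is attached through the C7' carbonyl, has no benzylic hydrogen and is the harder phenol to oxidize.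
Forward, the chain is joined first: a Stobbe condensation makes C2–C3 and an auxiliary-controlled aldol makes C4–C7'. The aldol also closes a temporary γ-lactone from the C7' oxygen to C9, which the next step reduces open; C7' is then oxidized and the phenols are freed.
The oxolane, the only ring of the target, closes last by anodic oxidation of ring A and capture of the quinone methide by the C5 hydroxyl.
Stereochemistry: C3 from Rh/Me-DuPhos hydrogenation of the Stobbe alkene; C4 from (R)-4-benzyloxazolidinone in a boron syn-aldol (the simpler trans aldol on a β-benzyl butyrolactone would deliver the C4 epimer); C2 from the ring closure, trans to the C3 hydroxymethyl.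

Key step: step 9

Assumption: the (S,S)-Me-DuPhos ligand is taken to give the (R) acid 5, the sense expected for itaconate-type half-esters; should the first run show the opposite sense, the (R,R) ligand is used instead.

**Route**

Step 1
Reactants: 1 syringaldehyde (4-hydroxy-3,5-dimethoxybenzaldehyde)
Product: 2 4-(benzyloxy)-3,5-dimethoxybenzaldehyde
Conditions: BnBr (1.1 equiv), K2CO3 (1.5 equiv), DMF, 60 °C
Reagents that add atoms: benzyl bromide, BrCc1ccccc1
Why: Williamson etherification of the phenoxide should proceed cleanly, and the aryl benzyl ether is chosen because it withstands alkoxide, rhodium-catalysed hydrogenation, boron triflate, borohydride and MnO2 and is removed later by hydrogenolysis.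

Step 2
Reactants: 2 4-(benzyloxy)-3,5-dimethoxybenzaldehyde; 3 dimethyl succinate
Product: 4 (3E)-4-[4-(benzyloxy)-3,5-dimethoxyphenyl]-3-(methoxycarbonyl)but-3-enoic acid
Conditions: NaOMe (2.2 equiv), MeOH, reflux; then aq HCl
Reagents that add atoms: none
Why: The Stobbe condensation joins the aldehyde carbon (C2) to a succinate α-carbon (C3) as a trisubstituted alkene, expected mainly as the E isomer, and at the same time differentiates the two carboxyls (C9 stays a methyl ester, C5 becomes the free acid).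

Step 3
Reactants: 4 (3E)-4-[4-(benzyloxy)-3,5-dimethoxyphenyl]-3-(methoxycarbonyl)but-3-enoic acid
Product: 5 (3R)-4-[4-(benzyloxy)-3,5-dimethoxyphenyl]-3-(methoxycarbonyl)butanoic acid
Conditions: H2 (5 bar), [Rh(cod)((S,S)-Me-DuPhos)]BF4 (1 mol%), NaOMe (0.1 equiv), MeOH, rt
Reagents that add atoms: none
Why: In this asymmetric hydrogenation of a β-aryl itaconate half-ester the carboxylate and the alkene chelate the cationic rhodium bisphospholane, so hydrogen should be delivered to one face and set C3 as R, while the homogeneous catalyst leaves the aryl benzyl ether intact.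

Step 4
Reactants: 5 (3R)-4-[4-(benzyloxy)-3,5-dimethoxyphenyl]-3-(methoxycarbonyl)butanoic acid; 6 (R)-4-benzyl-1,3-oxazolidin-2-one
Product: 8 methyl (2R)-2-[4-(benzyloxy)-3,5-dimethoxybenzyl]-4-[(4R)-4-benzyl-2-oxo-1,3-oxazolidin-3-yl]-4-oxobutanoate, via mixed pivalic anhydride 7 (not isolated)
Conditions: PivCl (1.05 equiv), Et3N (2.5 equiv), THF, −20 °C; then LiCl (1.1 equiv), 6 (1.0 equiv), −20 °C → rt
Reagents that add atoms: none
Why: N-Acylation of the oxazolidinone through the mixed anhydride should occur at the less hindered acyl carbonyl under LiCl/Et3N activation, and because no strong base is used the C3 centre α to the ester is not at risk.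

Step 5
Reactants: 8 methyl (2R)-2-[4-(benzyloxy)-3,5-dimethoxybenzyl]-4-[(4R)-4-benzyl-2-oxo-1,3-oxazolidin-3-yl]-4-oxobutanoate; 2 4-(benzyloxy)-3,5-dimethoxybenzaldehyde
Product: 11 (4R)-4-benzyl-3-{[(2R,3R,4R)-2-[4-(benzyloxy)-3,5-dimethoxyphenyl]-4-[4-(benzyloxy)-3,5-dimethoxybenzyl]-5-oxooxolan-3-yl]carbonyl}-1,3-oxazolidin-2-one, via Z-boron enolate 9 (not isolated), via open aldol adduct 10 (not isolated)
Conditions: Bu2BOTf (1.2 equiv), iPr2NEt (1.4 equiv), CH2Cl2, −78 → 0 °C; 2 (1.2 equiv), −78 → 0 °C; pH 7 buffer, MeOH, 30% H2O2, 0 °C; crude adduct, PPTS (0.1 equiv), CH2Cl2, rt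
Reagents that add atoms: none
Why: In this Evans boron syn-aldol, soft enolization should touch only the imide α-carbon (C4) and give the Z enolate, which adds to the aldehyde through a Zimmerman–Traxler chair on the face away from the auxiliary benzyl group, setting C4 (R in the adduct, the arrangement that reads S once C7' is a ketone) and C7' (R, removed later) under reagent control, after which the C7' hydroxyl closes onto the C9 methyl ester to give the all-trans γ-lactone.

Step 6
Reactants: 11 (4R)-4-benzyl-3-{[(2R,3R,4R)-2-[4-(benzyloxy)-3,5-dimethoxyphenyl]-4-[4-(benzyloxy)-3,5-dimethoxybenzyl]-5-oxooxolan-3-yl]carbonyl}-1,3-oxazolidin-2-one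
Product: 12 (1R,2S,3R)-1-[4-(benzyloxy)-3,5-dimethoxyphenyl]-3-[4-(benzyloxy)-3,5-dimethoxybenzyl]-2-(hydroxymethyl)butane-1,4-diol
Conditions: LiBH4 (6 equiv), MeOH (6 equiv), THF, 0 °C → rt
Reagents that add atoms: none
Why: Borohydride reduction should cleave the N-acyl oxazolidinone reductively to the C5 primary alcohol and open the γ-lactone to the C9 primary alcohol and the C7' carbinol in one operation, without touching a stereocentre and with release of the auxiliary for recovery.

Step 7
Reactants: 12 (1R,2S,3R)-1-[4-(benzyloxy)-3,5-dimethoxyphenyl]-3-[4-(benzyloxy)-3,5-dimethoxybenzyl]-2-(hydroxymethyl)butane-1,4-diol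
Product: 13 (2S,3R)-1-[4-(benzyloxy)-3,5-dimethoxyphenyl]-3-[4-(benzyloxy)-3,5-dimethoxybenzyl]-4-hydroxy-2-(hydroxymethyl)butan-1-one
Conditions: MnO2 (activated, 15 equiv), CH2Cl2, rt
Reagents that add atoms: none
Why: Chemoselective MnO2 oxidation should convert only the benzylic carbinol at C7' into the aryl ketone and leave the two saturated primary alcohols alone, under neutral conditions that do not epimerize C4.

Step 8
Reactants: 13 (2S,3R)-1-[4-(benzyloxy)-3,5-dimethoxyphenyl]-3-[4-(benzyloxy)-3,5-dimethoxybenzyl]-4-hydroxy-2-(hydroxymethyl)butan-1-one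
Product: 14 (2S,3R)-4-hydroxy-3-(4-hydroxy-3,5-dimethoxybenzyl)-1-(4-hydroxy-3,5-dimethoxyphenyl)-2-(hydroxymethyl)butan-1-one
Conditions: H2 (1 atm), Pd/C (10 wt% Pd, 5 mol%), EtOAc/MeOH 1:1, rt, stopped after uptake of 2 equiv H2
Reagents that add atoms: none
Why: Hydrogenolysis of the two aryl benzyl ethers over palladium on carbon at atmospheric pressure should be much faster than reduction of the para-oxygenated aryl ketone, and the neutral medium leaves C3 and C4 untouched.

Step 9
Reactants: 14 (2S,3R)-4-hydroxy-3-(4-hydroxy-3,5-dimethoxybenzyl)-1-(4-hydroxy-3,5-dimethoxyphenyl)-2-(hydroxymethyl)butan-1-one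
Product: 16 (4-hydroxy-3,5-dimethoxyphenyl)[(3S,4R,5S)-5-(4-hydroxy-3,5-dimethoxyphenyl)-4-(hydroxymethyl)oxolan-3-yl]methanone, via quinone methide 15 (not isolated)
Conditions: undivided cell, graphite anode, Pt cathode, constant current 2 mA cm−2, 2.1 F mol−1; Bu4NBF4 (0.1 M), 2,6-lutidine (3 equiv), MeCN/(CF3)2CHOH 9:1, 5 mM in 14, rt, Ar
Reagents that add atoms: none
Why: At the anode the ring A phenol loses an electron and, to 2,6-lutidine, its proton; the 2,6-dimethoxyphenoxyl radical is taken on to the p-quinone methide 15 by a second electron transfer with loss of a benzylic proton at C2 (or by disproportionation of two radicals), and the C5 hydroxyl then adds to the methide carbon with rearomatization, forming O1–C2 while protons are reduced to hydrogen at the cathode. The closest known reaction types are the anodic two-electron oxidation of 4-alkyl-2,6-dialkoxyphenols to quinone methides that are captured by oxygen nucleophiles and the DDQ-induced cyclization of 2,3-dibenzylbutane-1,4-diols to 2-aryloxolanes. The oxolane closes in the 5-exo-trig mode (a 1,6-oxa-Michael addition), whereas the C9 hydroxyl could only close a four-membered oxetane and is not expected to compete. The new centre C2 is controlled by C3: in the envelope-like transition state the flat quinone methide arm lies anti to the C3 hydroxymethyl group, so ring A should end trans to it (2S in the plan numbering), and since a para-hydroxybenzyl ether can in principle revert to 15, any 2,3-cis material has a path to the all-trans isomer. The step needs oxidation of ring A and not of ring B and a stop after two electrons: ring B is a 4-acylphenol with a higher oxidation potential and no benzylic hydrogen, and the charge is limited to about 2 F per mole at low current density and high dilution, which also disfavours intermolecular phenol coupling. C3 and C4 are spectators; C4 lies α to the ketone, but the medium is only weakly basic and the 3,4-trans arrangement already present is the stable one.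

**Compound list**

1 | syringaldehyde (4-hydroxy-3,5-dimethoxybenzaldehyde) | COc1cc(C=O)cc(OC)c1O | starting material
2 | 4-(benzyloxy)-3,5-dimethoxybenzaldehyde | COc1cc(C=O)cc(OC)c1OCc1ccccc1 | intermediate
3 | dimethyl succinate | COC(=O)CCC(=O)OC | starting material
4 | (3E)-4-[4-(benzyloxy)-3,5-dimethoxyphenyl]-3-(methoxycarbonyl)but-3-enoic acid | COC(=O)/C(CC(=O)O)=C/c1cc(OC)c(OCc2ccccc2)c(OC)c1 | intermediate
5 | (3R)-4-[4-(benzyloxy)-3,5-dimethoxyphenyl]-3-(methoxycarbonyl)butanoic acid | COC(=O)[C@H](Cc1cc(OC)c(OCc2ccccc2)c(OC)c1)CC(=O)O | intermediate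
6 | (R)-4-benzyl-1,3-oxazolidin-2-one | O=C1N[C@H](Cc2ccccc2)CO1 | starting material
7 | (3R)-4-[4-(benzyloxy)-3,5-dimethoxyphenyl]-3-(methoxycarbonyl)butanoic 2,2-dimethylpropanoic anhydride | COC(=O)[C@H](Cc1cc(OC)c(OCc2ccccc2)c(OC)c1)CC(=O)OC(=O)C(C)(C)C | intermediate (not isolated)
8 | methyl (2R)-2-[4-(benzyloxy)-3,5-dimethoxybenzyl]-4-[(4R)-4-benzyl-2-oxo-1,3-oxazolidin-3-yl]-4-oxobutanoate | COC(=O)[C@H](Cc1cc(OC)c(OCc2ccccc2)c(OC)c1)CC(=O)N1[C@H](Cc2ccccc2)COC1=O | intermediate
9 | methyl (2R,3Z)-2-[4-(benzyloxy)-3,5-dimethoxybenzyl]-4-[(4R)-4-benzyl-2-oxo-1,3-oxazolidin-3-yl]-4-[(dibutylboranyl)oxy]but-3-enoate | COC(=O)[C@H](Cc1cc(OC)c(OCc2ccccc2)c(OC)c1)/C=C(\OB(CCCC)CCCC)N1[C@H](Cc2ccccc2)COC1=O | intermediate (not isolated)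
10 | methyl (2R,3R)-2-[4-(benzyloxy)-3,5-dimethoxybenzyl]-3-{(R)-[4-(benzyloxy)-3,5-dimethoxyphenyl](hydroxy)methyl}-4-[(4R)-4-benzyl-2-oxo-1,3-oxazolidin-3-yl]-4-oxobutanoate | COC(=O)[C@H](Cc1cc(OC)c(OCc2ccccc2)c(OC)c1)[C@H]([C@@H](O)c1cc(OC)c(OCc2ccccc2)c(OC)c1)C(=O)N1[C@H](Cc2ccccc2)COC1=O | intermediate (not isolated)
11 | (4R)-4-benzyl-3-{[(2R,3R,4R)-2-[4-(benzyloxy)-3,5-dimethoxyphenyl]-4-[4-(benzyloxy)-3,5-dimethoxybenzyl]-5-oxooxolan-3-yl]carbonyl}-1,3-oxazolidin-2-one (all-trans lactone) | O=C1O[C@@H](c2cc(OC)c(OCc3ccccc3)c(OC)c2)[C@H](C(=O)N2[C@H](Cc3ccccc3)COC2=O)[C@H]1Cc1cc(OC)c(OCc2ccccc2)c(OC)c1 | intermediate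
12 | (1R,2S,3R)-1-[4-(benzyloxy)-3,5-dimethoxyphenyl]-3-[4-(benzyloxy)-3,5-dimethoxybenzyl]-2-(hydroxymethyl)butane-1,4-diol | OC[C@H](Cc1cc(OC)c(OCc2ccccc2)c(OC)c1)[C@@H](CO)[C@@H](O)c1cc(OC)c(OCc2ccccc2)c(OC)c1 | intermediate
13 | (2S,3R)-1-[4-(benzyloxy)-3,5-dimethoxyphenyl]-3-[4-(benzyloxy)-3,5-dimethoxybenzyl]-4-hydroxy-2-(hydroxymethyl)butan-1-one | OC[C@H](Cc1cc(OC)c(OCc2ccccc2)c(OC)c1)[C@@H](CO)C(=O)c1cc(OC)c(OCc2ccccc2)c(OC)c1 | intermediate
14 | (2S,3R)-4-hydroxy-3-(4-hydroxy-3,5-dimethoxybenzyl)-1-(4-hydroxy-3,5-dimethoxyphenyl)-2-(hydroxymethyl)butan-1-one | COc1cc(C[C@@H](CO)[C@@H](CO)C(=O)c2cc(OC)c(O)c(OC)c2)cc(OC)c1O | intermediate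
15 | 4-[(2R,3S)-4-hydroxy-3-(4-hydroxy-3,5-dimethoxybenzoyl)-2-(hydroxymethyl)butylidene]-2,6-dimethoxycyclohexa-2,5-dien-1-one | COC1=CC(=C[C@@H](CO)[C@@H](CO)C(=O)c2cc(OC)c(O)c(OC)c2)C=C(OC)C1=O | intermediate (not isolated)
16 | (4-hydroxy-3,5-dimethoxyphenyl)[(3S,4R,5S)-5-(4-hydroxy-3,5-dimethoxyphenyl)-4-(hydroxymethyl)oxolan-3-yl]methanone (2S,3R,4S in the plan numbering; all-trans) | COc1cc(C(=O)[C@@H]2CO[C@H](c3cc(OC)c(O)c(OC)c3)[C@H]2CO)cc(OC)c1O | target

**Step count and risks**

Total step count: 9. Longest linear sequence: 9 steps (1 to 16).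

Step 9. After the second electron transfer, the ring A phenoxonium ion may be attacked at its para (ipso) carbon by the C9 hydroxyl, a spiro-etherification that competes with loss of the benzylic proton. Further oxidation of the product phenol or of the more acidic ring B phenol may also consume charge. The fallback closes the ring by chemical hydride abstraction before the phenols are freed. It sets out from 13: DDQ (1.2 equiv) in dry CH2Cl2 over 4 Å molecular sieves at 0 °C should abstract hydride from the C2 methylene of the electron-rich ring A (ring B being deactivated by its ketone), and the C5 hydroxyl should trap the benzylic cation to give the bis-benzyl ether of the target F1. Hydrogenolysis (H2, Pd/C, EtOAc/MeOH) then comes back to the route at 16.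

Step 5. The facial preference of the auxiliary may be eroded by the adjacent C3 centre (a mismatched pairing), and the branched enolate may add sluggishly to the electron-rich aldehyde. The fallback gives up reagent control at C4 and relies on ring control followed by thermodynamic correction. It sets out from 5:
- The potassium salt is reduced at the ester with Ca(BH4)2 (from CaCl2 and NaBH4, EtOH) and lactonized with aq HCl to the β-benzyl lactone F2.
- Its lithium enolate (LiN(iPr)2, THF, −78 °C) should add to 2 anti to the benzyl group to give the trans aldol lactone F3.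
- LiAlH4 should give the C4-epimeric triol F4, MnO2 the C4-epimeric dibenzyl keto diol F5, and hydrogenolysis the C4-epimeric keto diol F6.
- Anodic oxidation as in step 9 should pass through the epimeric quinone methide F7 to the 3,4-cis oxolane F8.
- DBU (3 equiv, two being taken up by the phenols) in MeOH at rt should epimerize C4, which is α to the ketone, to the more stable all-trans arrangement, coming back to the route at 16.

Step 7. The hindered benzylic carbinol, hydrogen-bonded to two neighbouring hydroxyls, may oxidize slowly on MnO2, and long exposure may begin to attack the primary alcohols. The fallback is protect, oxidize, deprotect, setting out from 12. TBSCl (2.2 equiv) and imidazole in CH2Cl2 at 0 °C should silylate only the two primary hydroxyls to give the bis-silyl ether F9. Dess–Martin periodinane with NaHCO3 in CH2Cl2 should oxidize the remaining carbinol to the bis-silyl ketone F10. HF·pyridine in THF at 0 °C, a non-basic desilylation that avoids β-elimination and epimerization at C4, comes back to the route at 13.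

Further compounds
F1 | step 9 | [4-(benzyloxy)-3,5-dimethoxyphenyl]{(3S,4R,5S)-5-[4-(benzyloxy)-3,5-dimethoxyphenyl]-4-(hydroxymethyl)oxolan-3-yl}methanone | COc1cc(C(=O)[C@@H]2CO[C@H](c3cc(OC)c(OCc4ccccc4)c(OC)c3)[C@H]2CO)cc(OC)c1OCc1ccccc1
F2 | step 5 | (4R)-4-[4-(benzyloxy)-3,5-dimethoxybenzyl]oxolan-2-one | O=C1C[C@@H](Cc2cc(OC)c(OCc3ccccc3)c(OC)c2)CO1
F3 | step 5 | (3S,4R)-3-{[4-(benzyloxy)-3,5-dimethoxyphenyl](hydroxy)methyl}-4-[4-(benzyloxy)-3,5-dimethoxybenzyl]oxolan-2-one (both carbinol epimers) | O=C1OC[C@H](Cc2cc(OC)c(OCc3ccccc3)c(OC)c2)[C@H]1C(O)c1cc(OC)c(OCc2ccccc2)c(OC)c1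
F4 | step 5 | (2R,3R)-1-[4-(benzyloxy)-3,5-dimethoxyphenyl]-3-[4-(benzyloxy)-3,5-dimethoxybenzyl]-2-(hydroxymethyl)butane-1,4-diol (both C1 epimers) | OC[C@H](Cc1cc(OC)c(OCc2ccccc2)c(OC)c1)[C@H](CO)C(O)c1cc(OC)c(OCc2ccccc2)c(OC)c1
F5 | step 5 | (2R,3R)-1-[4-(benzyloxy)-3,5-dimethoxyphenyl]-3-[4-(benzyloxy)-3,5-dimethoxybenzyl]-4-hydroxy-2-(hydroxymethyl)butan-1-one | OC[C@H](Cc1cc(OC)c(OCc2ccccc2)c(OC)c1)[C@H](CO)C(=O)c1cc(OC)c(OCc2ccccc2)c(OC)c1
F6 | step 5 | (2R,3R)-4-hydroxy-3-(4-hydroxy-3,5-dimethoxybenzyl)-1-(4-hydroxy-3,5-dimethoxyphenyl)-2-(hydroxymethyl)butan-1-one | OC[C@H](Cc1cc(OC)c(O)c(OC)c1)[C@H](CO)C(=O)c1cc(OC)c(O)c(OC)c1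
F7 | step 5 | 4-[(2R,3R)-4-hydroxy-3-(4-hydroxy-3,5-dimethoxybenzoyl)-2-(hydroxymethyl)butylidene]-2,6-dimethoxycyclohexa-2,5-dien-1-one | COC1=CC(=C[C@@H](CO)[C@H](CO)C(=O)c2cc(OC)c(O)c(OC)c2)C=C(OC)C1=O
F8 | step 5 | (4-hydroxy-3,5-dimethoxyphenyl)[(3R,4R,5S)-5-(4-hydroxy-3,5-dimethoxyphenyl)-4-(hydroxymethyl)oxolan-3-yl]methanone | COc1cc(C(=O)[C@H]2CO[C@H](c3cc(OC)c(O)c(OC)c3)[C@H]2CO)cc(OC)c1O
F9 | step 7 | (1R,2S,3R)-1-[4-(benzyloxy)-3,5-dimethoxyphenyl]-3-[4-(benzyloxy)-3,5-dimethoxybenzyl]-4-[(tert-butyldimethylsilyl)oxy]-2-{[(tert-butyldimethylsilyl)oxy]methyl}butan-1-ol | CC(C)(C)[Si](C)(C)OC[C@H](Cc1cc(OC)c(OCc2ccccc2)c(OC)c1)[C@@H](CO[Si](C)(C)C(C)(C)C)[C@@H](O)c1cc(OC)c(OCc2ccccc2)c(OC)c1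
F10 | step 7 | (2S,3R)-1-[4-(benzyloxy)-3,5-dimethoxyphenyl]-3-[4-(benzyloxy)-3,5-dimethoxybenzyl]-4-[(tert-butyldimethylsilyl)oxy]-2-{[(tert-butyldimethylsilyl)oxy]methyl}butan-1-one | CC(C)(C)[Si](C)(C)OC[C@H](Cc1cc(OC)c(OCc2ccccc2)c(OC)c1)[C@@H](CO[Si](C)(C)C(C)(C)C)C(=O)c1cc(OC)c(OCc2ccccc2)c(OC)c1
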